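**Plan**
- Cuts, in retrosynthetic order: the C11–O aryl ether (isofraxidin plus a primary alcohol); C3–C4 of ring A (tertiary C4 radical onto a C3 nitrile); C1=C2 (olefination of a C1 aldehyde); last, C5–C6 and C9–C10 together.
- Enabling feature: ring B (C5–C6–C7–C8–C9–C10) is a cyclohexene whose C7=C8 bond faces the C5–C10 bond across the ring. It therefore unfolds into the diene C6=C7–C8(CH3)=C9–C11H2O and the (E)-enal C5=C10, which bears the C10 methyl, C1 as CHO and C4 as the isopropenyl carbon.
- Forward order: ring B forms first by asymmetric Diels–Alder reaction. The C2–C3 unit is then attached at C1, ring A closes at C3–C4 and gives the C3 ketone directly, and the coumarin is joined last.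
- Stereochemistry: C5, C9 and C10 all arise in the cycloaddition. The catalyst face sets C10, the E-enal geometry sets C5, and the E-diene geometry plus formyl-endo approach sets C9. No later step creates or touches a stereocentre.

Key step: step 4

Numbering: drimane numbering is used (decalin C1–C10, C11 = CH2O). Read from the SMILES, C11 lies on the face opposite to the C10 methyl (5R,9R,10S, trans-decalin), and the route is built for that isomer.
Assumption: the sense of induction of the (S)-catalyst is taken from the formyl C–H···O binding model of this catalyst class. If the adduct proved antipodal, the (R)-catalyst would be used with nothing else changed.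

Step 1
Reactants: 1 (E)-3-methylpent-2-en-4-yn-1-ol
Product: 2 tert-butyl{[(2E)-3-methylpent-2-en-4-yn-1-yl]oxy}diphenylsilane
Conditions: TBDPSCl, imidazole, CH2Cl2, 0 °C → rt
Reagents that add atoms: tert-butyl(chloro)diphenylsilane, CC(C)(C)[Si](Cl)(c1ccccc1)c1ccccc1
Why: Imidazole-promoted silylation of a primary alcohol gives a bulky, weakly Lewis-basic ether that should not compete for boron in step 4, should survive steps 5–7 and can be removed by fluoride beside the C3 ketone.

Step 2
Reactants: 2 silyl enyne
Product: 3 tert-butyl{[(2E)-3-methylpenta-2,4-dien-1-yl]oxy}diphenylsilane (C6=C7–C8(CH3)=C9–C11 diene)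
Conditions: H2 (1 atm, stopped after 1 equiv), Pd/CaCO3 poisoned with Pb(OAc)2, quinoline, hexane, rt
Reagents that add atoms: none
Why: Semihydrogenation of a terminal alkyne over lead-poisoned palladium should stop at the vinyl group when quinoline is present and uptake is limited, and it leaves the E-trisubstituted alkene geometry unchanged.

Step 3
Reactants: 4 methacrolein; 5 2-(triphenylphosphoranylidene)propanal
Product: 6 (E)-2,4-dimethylpenta-2,4-dienal
Conditions: 4 (3 equiv), BHT (trace), toluene, 80 °C, sealed vessel
Reagents that add atoms: none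
Why: Wittig olefination with a formyl-stabilised ylide is E-selective, and the excess of volatile 4 together with the lower electrophilicity of the α-methyl enal product should hold back a second olefination.

Step 4
Reactants: 3 silyloxymethyl diene; 6 (E)-2,4-dimethylpenta-2,4-dienal
Product: 7 (1S,2R,6S)-2-{[(tert-butyldiphenylsilyl)oxy]methyl}-1,3-dimethyl-6-(prop-1-en-2-yl)cyclohex-3-ene-1-carbaldehyde (ring B; C1 formyl on C10; isopropenyl on C5; CH2OSi on C9)
Conditions: (S)-3,3-diphenyl-1-(2-methylphenyl)tetrahydro-1H,3H-pyrrolo[1,2-c][1,3,2]oxazaborole (20 mol %), Tf2NH (18 mol %), 3 (1.5 equiv), CH2Cl2, −78 → −20 °C; Et3N quench in the cold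
Reagents that add atoms: none
Why: The boron cation binds the formyl oxygen of s-trans 6 and holds it by a formyl C–H···O contact, which lowers the LUMO of C5=C10 so that 3 adds in a concerted but asynchronous [4π+2π] event in which C6–C5 bonding runs ahead of C9–C10 bonding. The closest known reaction type is the oxazaborolidinium-catalysed enantioselective Diels–Alder reaction of α-substituted and α,β-disubstituted enals (methacrolein, tiglaldehyde) with acyclic dienes. Ring B closes by intermolecular suprafacial–suprafacial [4+2] cycloaddition, both σ-bonds (C5–C6 and C9–C10) forming in the same step and the π-bond ending at C7=C8 with the C8 methyl and C11 already in place. C10 is set by the catalyst, whose phenyl group next to the bound enal covers one face so that the diene takes the open one (the model predicts 10S for the (S)-catalyst); C5 follows from the E geometry of 6, which places C1 and C4 trans on ring B (the later trans-decalin); C9 follows from the E geometry of 3 and the formyl-endo transition state, which places C11 cis to C1 and anti to the C10 methyl. The required regiochemistry (C9 to C10) rests on the unsubstituted, large-coefficient terminus C6 taking the hindered β-carbon C5 in the short bond, an "ortho" preference of the C9 substituent that steric demand reinforces against the weaker "para" pull of the C8 methyl, while endo selectivity is helped by the flat formyl group being the smaller neighbour for C11 and by the isopropenyl group going exo. Site selectivity within 6 rests on A(1,3) strain between the C10 methyl and the isopropenyl group, which twists the second alkene out of conjugation so that it is not activated, and on the inside methyl at C10, which keeps 6 from reacting as a diene.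

Step 5
Reactants: 7 ring B aldehyde
Product: 8 (2E)-3-[(1S,2R,6S)-2-{[(tert-butyldiphenylsilyl)oxy]methyl}-1,3-dimethyl-6-(prop-1-en-2-yl)cyclohex-3-en-1-yl]prop-2-enenitrile
Conditions: (EtO)2P(O)CH2CN, NaH, THF, 0 → 40 °C
Reagents that add atoms: diethyl cyanomethylphosphonate, CCOP(=O)(CC#N)OCC
Why: Horner–Wadsworth–Emmons olefination with the small, strongly nucleophilic cyanomethylphosphonate anion suits a non-enolisable aldehyde on a quaternary carbon, the E/Z outcome is irrelevant because C1=C2 is reduced next, and C10 cannot epimerise.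

Step 6
Reactants: 8 unsaturated nitrile
Product: 9 3-[(1S,2R,6S)-2-{[(tert-butyldiphenylsilyl)oxy]methyl}-1,3-dimethyl-6-(prop-1-en-2-yl)cyclohex-3-en-1-yl]propanenitrile
Conditions: Mg turnings, MeOH, 0 °C → rt
Reagents that add atoms: none
Why: Dissolving-metal conjugate reduction of an α,β-unsaturated nitrile by magnesium in methanol proceeds by electron transfer to the conjugated π-system only, so the isolated isopropenyl and C7=C8 alkenes, the nitrile and the silyl ether should be left alone.

Step 7
Reactants: 9 saturated nitrile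
Product: 11 (4aS,5R,8aR)-5-{[(tert-butyldiphenylsilyl)oxy]methyl}-1,1,4a,6-tetramethyl-3,4,4a,5,8,8a-hexahydronaphthalen-2(1H)-one, via N-H ketimine 10 (not isolated)
Conditions: Fe(acac)3 (30 mol %), PhSiH3 (3 equiv), EtOH, Ar, 60 °C; then 1 M HCl, THF, rt
Reagents that add atoms: water, O
Why: In this hydrogen-atom-transfer-initiated alkene–nitrile radical cyclisation the iron hydride made from Fe(acac)3 and PhSiH3 gives H• to the CH2 terminus of the 1,1-disubstituted alkene (faster than to the trisubstituted C7=C8, as in limonene-type dienes), the tertiary C4 radical closes ring A 6-exo-dig on the nitrile carbon held trans-diequatorial to it, and the iminyl radical is reduced to imine 10, which acid hydrolyses to the C3 ketone without forming or disturbing a stereocentre.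

Step 8
Reactants: 11 silyl ether ketone
Product: 12 (4aS,5R,8aR)-5-(hydroxymethyl)-1,1,4a,6-tetramethyl-3,4,4a,5,8,8a-hexahydronaphthalen-2(1H)-one (11-hydroxy-9-epi-drim-7-en-3-one)
Conditions: TBAF, THF, 0 °C → rt
Reagents that add atoms: none
Why: Fluoride-induced silyl ether cleavage is orthogonal to the ketone and the alkene, and the C3 ketone has no adjacent stereocentre that the mildly basic medium could scramble.

Step 9
Reactants: 12 hydroxy ketone; 13 isofraxidin (7-hydroxy-6,8-dimethoxy-2H-chromen-2-one)
Product: 14 7-{[(1R,4aR,8aS)-2,5,5,8a-tetramethyl-6-oxo-1,4,4a,5,6,7,8,8a-octahydronaphthalen-1-yl]methoxy}-6,8-dimethoxy-2H-chromen-2-one (CNP0127079.1)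
Conditions: PPh3, DIAD, THF, 0 °C → rt
Reagents that add atoms: none
Why: In the Mitsunobu etherification the acidic 7-OH of 13 protonates the phosphine–azodicarboxylate adduct and its phenoxide displaces the C11 oxyphosphonium group by SN2 at a primary carbon, so no stereocentre is involved and the hindered C3 ketone stays a spectator.

**Compound list**
1 | (E)-3-methylpent-2-en-4-yn-1-ol | C#C/C(C)=C/CO | starting material
2 | tert-butyl{[(2E)-3-methylpent-2-en-4-yn-1-yl]oxy}diphenylsilane | C#C/C(C)=C/CO[Si](c1ccccc1)(c1ccccc1)C(C)(C)C | intermediate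
3 | tert-butyl{[(2E)-3-methylpenta-2,4-dien-1-yl]oxy}diphenylsilane | C=C/C(C)=C/CO[Si](c1ccccc1)(c1ccccc1)C(C)(C)C | intermediate
4 | methacrolein | CC(=C)C=O | starting material
5 | 2-(triphenylphosphoranylidene)propanal | CC(C=O)=P(c1ccccc1)(c1ccccc1)c1ccccc1 | starting material
6 | (E)-2,4-dimethylpenta-2,4-dienal | CC(=C)/C=C(\C)C=O | intermediate
7 | (1S,2R,6S)-2-{[(tert-butyldiphenylsilyl)oxy]methyl}-1,3-dimethyl-6-(prop-1-en-2-yl)cyclohex-3-ene-1-carbaldehyde | CC(C)(C)[Si](c1ccccc1)(c1ccccc1)OC[C@@H]1C(C)=CC[C@@H](C(C)=C)[C@]1(C)C=O | intermediate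
8 | (2E)-3-[(1S,2R,6S)-2-{[(tert-butyldiphenylsilyl)oxy]methyl}-1,3-dimethyl-6-(prop-1-en-2-yl)cyclohex-3-en-1-yl]prop-2-enenitrile | CC(C)(C)[Si](c1ccccc1)(c1ccccc1)OC[C@@H]1C(C)=CC[C@@H](C(C)=C)[C@]1(C)/C=C/C#N | intermediate
9 | 3-[(1S,2R,6S)-2-{[(tert-butyldiphenylsilyl)oxy]methyl}-1,3-dimethyl-6-(prop-1-en-2-yl)cyclohex-3-en-1-yl]propanenitrile | CC(C)(C)[Si](c1ccccc1)(c1ccccc1)OC[C@@H]1C(C)=CC[C@@H](C(C)=C)[C@]1(C)CCC#N | intermediate
10 | (4aS,5R,8aR)-5-{[(tert-butyldiphenylsilyl)oxy]methyl}-1,1,4a,6-tetramethyl-3,4,4a,5,8,8a-hexahydronaphthalen-2(1H)-imine | CC(C)(C)[Si](c1ccccc1)(c1ccccc1)OC[C@@H]1C(C)=CC[C@H]2C(C)(C)C(=N)CC[C@]12C | intermediate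
11 | (4aS,5R,8aR)-5-{[(tert-butyldiphenylsilyl)oxy]methyl}-1,1,4a,6-tetramethyl-3,4,4a,5,8,8a-hexahydronaphthalen-2(1H)-one | CC(C)(C)[Si](c1ccccc1)(c1ccccc1)OC[C@@H]1C(C)=CC[C@H]2C(C)(C)C(=O)CC[C@]12C | intermediate
12 | (4aS,5R,8aR)-5-(hydroxymethyl)-1,1,4a,6-tetramethyl-3,4,4a,5,8,8a-hexahydronaphthalen-2(1H)-one | OC[C@@H]1C(C)=CC[C@H]2C(C)(C)C(=O)CC[C@]12C | intermediate
13 | isofraxidin | COc1cc2ccc(=O)oc2c(OC)c1O | starting material
14 | 7-{[(1R,4aR,8aS)-2,5,5,8a-tetramethyl-6-oxo-1,4,4a,5,6,7,8,8a-octahydronaphthalen-1-yl]methoxy}-6,8-dimethoxy-2H-chromen-2-one | COc1cc2ccc(=O)oc2c(OC)c1OC[C@@H]1C(C)=CC[C@H]2C(C)(C)C(=O)CC[C@]12C | target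

**Totals**
Total step count: 9.
Longest linear sequence: 8 steps (1 → 14 by steps 1, 2 and 4–9). Step 3 is the side branch.

**Steps most likely to fail**

Step 4. The cycloaddition may be too slow at the crowded trisubstituted C5=C10 bond. Acid-induced oligomerisation of the diene, addition across the isopropenyl double bond, or loss of regio- and endo-control could then take over.
The fallback sets out from 5 and 3 and comes back at 8. It keeps the same two bond formations but raises C4 to the ketone level.
- Wittig reaction of 5 with aqueous methylglyoxal (CH2Cl2–water, rt) should give (E)-2-methyl-4-oxopent-2-enal F1. Its C5=C10 bond is activated from both ends and it has no second alkene.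
- Cycloaddition of F1 with 3 under the same boron cation, bound at the less hindered formyl oxygen, should give the keto aldehyde (1R,2R,6R)-6-acetyl-2-{[(tert-butyldiphenylsilyl)oxy]methyl}-1,3-dimethylcyclohex-3-ene-1-carbaldehyde F2.
- Horner–Wadsworth–Emmons reaction with (EtO)2P(O)CH2CN and NaH takes the aldehyde in preference to the methyl ketone and gives the keto nitrile (2E)-3-[(1R,2R,6R)-6-acetyl-2-{[(tert-butyldiphenylsilyl)oxy]methyl}-1,3-dimethylcyclohex-3-en-1-yl]prop-2-enenitrile F3.
- Wittig methylenation of the acetyl group (Ph3PCH3Br, KN(SiMe3)2, THF, −78 °C → rt) then gives 8. The trans arrangement at C5 is the more stable one, so enolisation should not cost the stereocentre.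

Step 7. Early hydrogen delivery to the tertiary C4 radical (net hydrogenation of the isopropenyl group) may outrun the slow 6-exo attack on the nitrile. Hydrogen-atom transfer to C7=C8 may also set in.
The fallback sets out from 9 and comes back at 11. It replaces the C≡N acceptor by C=O, which takes carbon radicals in the 6-exo mode much faster, at the cost of two redox steps.
- i-Bu2AlH (toluene, −78 °C, aqueous acid work-up) gives 3-[(1S,2R,6S)-2-{[(tert-butyldiphenylsilyl)oxy]methyl}-1,3-dimethyl-6-(prop-1-en-2-yl)cyclohex-3-en-1-yl]propanal F4.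
- Reductive alkene–aldehyde radical cyclisation (Fe(acac)3, PhSiH3, EtOH, 60 °C) should close ring A to (2S,4aS,5R,8aR)-5-{[(tert-butyldiphenylsilyl)oxy]methyl}-1,1,4a,6-tetramethyl-1,2,3,4,4a,5,8,8a-octahydronaphthalen-2-ol F5. The equatorial C3 alcohol is expected, and either epimer serves.
- Dess–Martin oxidation gives 11.

Step 9. Displacement at C11, a β-branched primary carbon next to the quaternary C10, by a phenol flanked by two methoxy groups may be slow. Elimination towards C9 or alkylation of the reduced azodicarboxylate could then compete.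
The fallback sets out from 12 and comes back at 14. It separates activation from substitution.
- MsCl and Et3N (CH2Cl2, 0 °C) give [(1R,4aR,8aS)-2,5,5,8a-tetramethyl-6-oxo-1,4,4a,5,6,7,8,8a-octahydronaphthalen-1-yl]methyl methanesulfonate F6.
- F6 is heated with 13 and Cs2CO3 in DMF (60 °C), so that the naked caesium phenoxide performs the SN2 step and gives 14.

**Further compounds**
F1 | step 4 | (E)-2-methyl-4-oxopent-2-enal | CC(=O)/C=C(\C)C=O
F2 | step 4 | (1R,2R,6R)-6-acetyl-2-{[(tert-butyldiphenylsilyl)oxy]methyl}-1,3-dimethylcyclohex-3-ene-1-carbaldehyde | CC(C)(C)[Si](c1ccccc1)(c1ccccc1)OC[C@@H]1C(C)=CC[C@@H](C(C)=O)[C@]1(C)C=O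
F3 | step 4 | (2E)-3-[(1R,2R,6R)-6-acetyl-2-{[(tert-butyldiphenylsilyl)oxy]methyl}-1,3-dimethylcyclohex-3-en-1-yl]prop-2-enenitrile | CC(C)(C)[Si](c1ccccc1)(c1ccccc1)OC[C@@H]1C(C)=CC[C@@H](C(C)=O)[C@]1(C)/C=C/C#N
F4 | step 7 | 3-[(1S,2R,6S)-2-{[(tert-butyldiphenylsilyl)oxy]methyl}-1,3-dimethyl-6-(prop-1-en-2-yl)cyclohex-3-en-1-yl]propanal | CC(C)(C)[Si](c1ccccc1)(c1ccccc1)OC[C@@H]1C(C)=CC[C@@H](C(C)=C)[C@]1(C)CCC=O
F5 | step 7 | (2S,4aS,5R,8aR)-5-{[(tert-butyldiphenylsilyl)oxy]methyl}-1,1,4a,6-tetramethyl-1,2,3,4,4a,5,8,8a-octahydronaphthalen-2-ol | CC(C)(C)[Si](c1ccccc1)(c1ccccc1)OC[C@@H]1C(C)=CC[C@H]2C(C)(C)[C@@H](O)CC[C@]12C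
F6 | step 9 | [(1R,4aR,8aS)-2,5,5,8a-tetramethyl-6-oxo-1,4,4a,5,6,7,8,8a-octahydronaphthalen-1-yl]methyl methanesulfonate | CS(=O)(=O)OC[C@@H]1C(C)=CC[C@H]2C(C)(C)C(=O)CC[C@]12C
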